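(The runs are calculated from invented constants; the scatter is artificial.)

4 questions are put to these flasks, and this examination presses on the last of them: how much substrate remains in Thursday's run at 27 min.

| flask | substrate | reagent | free catalyst | time |
|---|---|---|---|---|
| Sunday's | 0.100 M | 0.100 M | 5.00 × 10⁻⁴ M |  |
| Friday's | 0.0400 M | 0.0400 M | 5.00 × 10⁻⁴ M |  |
| Monday's | 0.300 M | 0.100 M | 5.00 × 10⁻⁴ M |  |
| Saturday's | 0.100 M | 0.200 M | 5.00 × 10⁻⁴ M |  |
| Thursday's | 0.720 M | 0.100 M | 5.00 × 10⁻⁴ M | 27 min |

| Sunday's run: time / min | Sunday's run: [substrate] / M | Friday's run: time / min | Friday's run: [substrate] / M | Monday's run: time / min | Monday's run: [substrate] / M | Saturday's run: time / min | Saturday's run: [substrate] / M |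
|---|---|---|---|---|---|---|---|
| 0.97 | 0.0980 | 0.97 | 0.0415 | 0.97 | 0.2966 | 0.97 | 0.0990 |
| 2.9 | 0.0955 | 2.9 | 0.0388 | 2.9 | 0.2915 | 2.9 | 0.0902 |
| 5.6 | 0.0911 | 5.6 | 0.0360 | 5.6 | 0.2853 | 5.6 | 0.0878 |
| 8.9 | 0.0863 | 8.9 | 0.0329 | 8.9 | 0.2746 | 8.9 | 0.0798 |
| 13 | 0.0803 | 13 | 0.0324 | 13 | 0.2652 | 13 | 0.0700 |
| 17 | 0.0735 | 17 | 0.0333 | 17 | 0.2565 | 17 | 0.0653 |
| 22 | 0.0686 | 22 | 0.0302 | 22 | 0.2471 | 22 | 0.0566 |
| 27 | 0.0636 | 27 | 0.0273 | 27 | 0.2418 | 27 | 0.0522 |

(scatter of a reading: 0.001 M)

- Overall: substrate + reagent -> target, with free catalyst as catalyst.
- Constant volume, constant temperature.
- What is held in complexes is read along with the free species.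
- "The second partner" is reagent.
- An order is taken over about fifteen percent of the charge, up and down.

* order of the initial rate in [substrate], near the charge of the Sunday's run, the rate being that where two percent of its substrate are target (one fixed amount of target, the same in the runs compared)
* order of the initial rate in [reagent], near the charge of the Sunday's run, the rate being that where two percent of its substrate are target
* the Friday's run starts with 0.0600 M less of substrate and of reagent than the Sunday's run, and with no target. Compared where both hold the same amount of substrate, once fifteen percent of what the Friday's run was charged with has turned into target, is the Friday's run faster, slower or alike (within a tenth)?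
* substrate in the Thursday's run at 27 min, as a share of the substrate charged

*What can you read most directly from the runs?*

The substrate used by the last reading. Sunday's run has used 0.0364 M by 27 min, and Monday's run has used 0.0582 M. Each reading has a scatter of 0.001 M.

*Those two runs differ in what?*

In the substrate charge, which is 3.00 times as large in Monday's run. Their reagent and free catalyst charges are equal. So I take the ratio of the amounts used, 1.60, and ask what power of the charge ratio gives it. The answer is 0.427. I call this power the turnover exponent n: the logarithm of the ratio of substrate used by a fixed time, over the logarithm of the ratio of substrate charged, with equal reagent and catalyst charges.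

*Is n the order you were asked for?*

No. The order belongs to one early moment, whereas n covers the whole 27 min. The comparison drifts: at 8.9 min the same ratio of amounts used reads 1.85, and at 27 min it reads 1.60. Meanwhile Monday's run has taken 58.2% of its reagent and Sunday's run 36.4%. So n belongs to this time and this reagent charge, and Thursday's run shares both, with 0.100 M of reagent.

*Then what is my reckoning for Thursday's run?*

Sunday's amount used, multiplied by the substrate charge ratio raised to n, gives 0.0846 M.

*Does Thursday's reagent allow that?*

Yes. Reagent is the limiting reagent in Thursday's run, and this amount is 84.6% of its charge. My reckoning therefore leaves 88.3% of Thursday's substrate. The weak spot is that 0.720 M lies beyond any substrate charge yet run.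

The forecast differs from my figure. It gives 90.8% for Thursday's run, with the turnover “limited by reagent and saturation”. It puts the orders at 0.62 in substrate and 0.6 in reagent, and it calls Friday's run faster.

The flask gives orders of 0.73 in substrate and 0.51 in reagent. The rate of target formation in Friday's run, over that in Sunday's run at the point compared, is 1.0, so the two are alike. Thursday's run keeps 88.7% of its substrate.

    free catalyst + substrate ⇌ catalyst-substrate complex, settled at all times (3.040 M⁻¹)
    free catalyst + reagent ⇌ catalyst-reagent complex, settled at all times (17.40 M⁻¹)
    catalyst-substrate complex + catalyst-reagent complex → target + 2 free catalyst (75000 M⁻¹ min⁻¹)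
    substrate + reagent → target (0.09120 M⁻¹ min⁻¹)
    catalyst-substrate complex + substrate ⇌ doubly bound catalyst, settled at all times (11.40 M⁻¹)

Thursday's run used 0.0815 M, which puts n from Sunday's run to Thursday's run at 0.409, beside the 0.427 read from Monday's run. The direct turning of substrate and reagent into target carries that turnover: with that step taken away, Thursday's run keeps 99.5% of its substrate instead of 88.7%.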